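## The problem

The target is a (2S)-5-hydroxy-7-methoxyflavanone whose ring A has no hydrogen left: C6 and C8 each carry the same 2-hydroxy-5-(2-hydroxybenzyl)benzyl arm, so four diarylmethane C–C bonds must be made besides the flavanone itself. In each arm the inner CH2 joins ring A to the carbon ortho to the hydroxyl of the inner phenol ring D, and the outer CH2 joins C5 of ring D, para to that hydroxyl, to the carbon ortho to the hydroxyl of the outer phenol ring E. Every ring involved is an electron-rich phenol, so benzylation by a free hydroxybenzyl cation or ortho-quinone methide runs on to oligomers unless the open positions are limited. C2 is the only stereocentre and nothing else in the molecule can control it, so it is best bought, in (S)-pinostrobin (1). It must then be shielded from the one process that erases it, the retro-oxa-Michael opening of ring C through the C3 enolate, which rules out hydroxide, alkoxide and hot amine bases and limits heat and acid. The C7 methyl ether further excludes deprotection by strong Lewis acids. The enabling feature is that a bromine at C5 of ring D is already present in the commercial salicyl alcohol 2. It blocks the position that over-benzylation would hit, and it later marks the carbon where ring E is attached by cross-coupling.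

## Retrosynthesis

**11 from 10.** No skeletal bond is cut; the five phenols of 11 are released from pentaacetate 10. Acetates are preferred to ethers because acid-catalysed methanolysis removes them without touching the C7 methyl ether or ring C. Methyl ethers would need Lewis acids that also attack the C7 methoxy group, and benzyl ethers would need hydrogenolysis next to the benzylic C2–O bond. The forward step must cleave five esters without base.

**10 from 7 and 9.** The two bonds between C5 of each ring D and the outer CH2 are cut, giving dibromide 7 and two molecules of the benzylic zinc reagent 9. Cutting on the other side of the same CH2 would demand an ortho-selective reaction on a ring E phenol and leave ring D one oxidation level too high. Cutting the inner bonds last would bring in a complete arm whose ring E has to survive an ortho-quinone methide reaction. The chosen cut pairs an aryl bromide with a benzylic zinc chloride, which couple under neutral palladium catalysis at room temperature. Each cut removes a C7 unit, and the precursor 7 contains only rings A to D. The forward reaction must run twice on one molecule, consume two molecules of 9, tolerate a ketone and aryl acetates, and need no base.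

**9 from 8.** The C–Zn bond is traced back to the C–Cl bond of catalogue chloride 8 by direct zinc insertion. The acetate is already in place and matches the protecting groups of 7, so one deprotection serves both fragments.

**7 from 6.** The three O-acetyl bonds are cut. Acetylation of triphenol 6 removes the acidic protons that would quench 9 and makes the rings less electron-rich. It adds one step and no selectivity problem, since all three hydroxyls are to be acylated; it is run cold with pyridine so that ring C stays closed.

**6 from 1 and 2.** The two bonds between ring A (C6 and C8) and the inner CH2 groups are cut, giving 1 and two molecules of 2. The electrophile is ortho-quinone methide 3, formed from 2, and the reaction passes through the monobenzyl compounds 4 and 5, which converge on 6 when the second molecule of 2 is taken up. Building ring C after the arms would require an asymmetric cyclisation. Cross-coupling at a ring A dihalide would have to distinguish ring A halides from the bromine in the reagent. Direct benzylation of 1 uses the nucleophilicity that ring A has by nature, and it takes over the whole flavanone and the stereocentre from the chiral pool. The forward reaction must benzylate twice, prefer ring A over the bromophenol rings, and leave C2 untouched.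

## Roads not taken

**Alternative 1:** The cut runs between ring A and ring C, through the C8a–O1 and C4a–C4 bonds. The key step would give the ortho-hydroxyaryl ynone A1 from the hexasubstituted 2-silylaryl triflate A2 and phenylpropiolic acid A3. Fluoride releases the C4a≡C8a aryne, the carboxylate oxygen adds at C8a, and the aryl anion at C4a captures the acyl carbon.
- Merits: the C5 oxygen of A2 steers the oxygen nucleophile to the distal aryne carbon, so the regiochemistry is predictable. One C–O and one C–C bond to ring A form in a single step, and no stereocentre is exposed to benzylation chemistry.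
- Weak points: A2 must already carry both complete arms, so all four diarylmethane bonds have to be solved beforehand on a benzene ring that also needs adjacent silyl and triflate groups. A1 is at the alkynone oxidation level: 6-endo closure gives flavone A4, with 5-exo closure as a competitor. C2 would then have to be created by enantioselective conjugate reduction of a fully substituted 2-arylchromone, which has no dependable precedent. The arm at C8 also hinders the attack at C8a that the C5 oxygen favours.
- Comparison: this road is better in one respect. Its optical purity does not depend on a purchased centre surviving Lewis acid and acylation steps, and both enantiomers and other ring B groups would be accessible. The chosen plan sets against this five steps in place of well over a dozen, and a stereocentre that needs no asymmetric step.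

**Alternative 2:** The inner bonds between each inner benzylic carbon and ring D are made last. The key step would give bis(sulfide) A5 from the ring A bis(methylsulfanylmethyl) flavanone A6 and two molecules of the ring D–ring E phenol A7. Each sulfide is chlorinated at sulfur by an N-chloroimide, the phenol oxygen of A7 displaces chloride, a tertiary amine deprotonates the benzylic carbon, and the ylide shifts [2,3] onto the ortho carbon of ring D.
- Merits: the five-membered cyclic transition state delivers carbon only ortho to the ring D oxygen. A7 is para-substituted, so no blocking group is needed, and the route is convergent.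
- Weak points: the key step needs an amine base in the presence of a 5-acetoxyflavanone, which is the ring C opening pathway to be avoided. Ylide formation at the S-methyl group competes with the crowded benzylic carbon and would give the wrong constitution. Electrophilic chlorine can attack the electron-rich rings. A6 is not directly available from 1, because ortho-thiomethylation reaches only C6, the one position ortho to a free hydroxyl. A7 needs its own diarylmethane synthesis. After the key step a reductive desulfurisation next to the C4 ketone and the benzylic C2–O bond is required, then two kinds of protecting group must be removed.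
- Comparison: regiocontrol at ring D by pericyclic geometry is at least as rigorous as the bromine marker, and no metal-catalysed coupling is run on the full skeleton. The chosen plan sets against this the formation of both inner bonds on unprotected 1 in one base-free step, no sulfur to remove, and about three fewer steps.

**Alternative 3:** The outer bonds are cut on the far side of the outer carbon, between it and ring E. The key step would give bis(benzodioxaborin) A8 from dialdehyde A9, phenol A10 and phenylboronic acid A11. The boronic acid esterifies the phenol, the aldehyde coordinates to boron, the ortho carbon of the phenol attacks the carbonyl carbon within this assembly, and the alkoxide closes the dioxaborin ring, twice over.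
- Merits: ortho specificity at ring E is enforced by the boron tether and matches the bromine marker in rigour. A10 is the cheapest possible ring E source, and no palladium or organometallic reagent is needed.
- Weak points: A8 is one oxidation level too high at both outer carbons. Removing the benzylic oxygens by ionic hydrogenation is an extra step that passes through quinone-methide-like cations next to several oxygen nucleophiles. The condensation needs a carboxylic acid catalyst in hot aromatic solvent with water removal for many hours, which is harsher on ring C than any step of the chosen route. A9 is harder to reach than 7, because a formyl group makes the salicyl alcohol a poorer quinone methide precursor and can itself condense with ring A, so it would have to be masked. Both carbinol carbons arise as epimer mixtures, which complicates analysis.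
- Comparison: this road is better in reagent cost and in avoiding metal catalysis. The chosen plan sets against this bond formation at the correct oxidation level, neutral room-temperature conditions in the key step, a bromine that is inert during the ring A benzylation, and about two fewer steps.

Key step: step 4

Remark: (S)-pinostrobin (1), alcohol 2 and chloride 8 are taken as catalogue compounds, and the optical purity of purchased 1 is assumed to be confirmed by chiral HPLC before use.

## Route

Step 1
Reactants: 1 (S)-pinostrobin; 2 5-bromo-2-hydroxybenzyl alcohol (two molecules are incorporated)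
Product: 6 (2S)-6,8-bis(5-bromo-2-hydroxybenzyl)-5-hydroxy-7-methoxyflavanone, via 4-bromo-6-methylidenecyclohexa-2,4-dien-1-one 3 (not isolated), via (2S)-6-(5-bromo-2-hydroxybenzyl)pinostrobin 4 (not isolated), via (2S)-8-(5-bromo-2-hydroxybenzyl)pinostrobin 5 (not isolated)
Conditions: 2 (2.6 equiv, in portions), ZnCl2 (2 equiv), 1,4-dioxane, 100 °C
Reagents that add atoms: 5-bromo-2-hydroxybenzyl alcohol (second molecule of 2), OCc1cc(Br)ccc1O
Why: Lewis-acid-promoted Friedel–Crafts benzylation through an ortho-quinone methide, a reaction type known for 5-hydroxyflavanones and 2-hydroxybenzyl alcohols: ZnCl2 ionises 2 to 3 (or its zinc-bound equivalent) with loss of water, and 3 is captured by C6 and C8 of ring A, the only strongly nucleophilic C–H positions present, so that one molecule of 2 gives 4 and 5 and a second molecule of 2 converts both into the common product 6. The bromine blocks the para position of the reagent's own ring and lowers its nucleophilicity, so self-condensation and attack on ring D should be slower than attack by ring A. No base is present and ring B has no donor to assist ionisation at C2, so the (S) centre should persist, which is checked by chiral HPLC on 6.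

Step 2
Reactants: 6 (2S)-6,8-bis(5-bromo-2-hydroxybenzyl)-5-hydroxy-7-methoxyflavanone
Product: 7 (2S)-5-acetoxy-6,8-bis(2-acetoxy-5-bromobenzyl)-7-methoxyflavanone
Conditions: Ac2O (4 equiv), pyridine, DMAP (cat.), CH2Cl2, 0 °C to rt
Reagents that add atoms: acetic anhydride, CC(=O)OC(C)=O
Why: Standard O-acetylation with nucleophilic catalysis, in which three molecules of acetic anhydride each deliver one acetyl group; DMAP is needed for the hydrogen-bonded C5 hydroxyl, and pyridine at or below room temperature is the usual way to acetylate optically active flavanones without ring opening. The acetates remove the acidic protons that would destroy the organozinc reagent.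

Step 3
Reactants: 8 2-(chloromethyl)phenyl acetate
Product: 9 2-acetoxybenzylzinc chloride
Conditions: Zn dust, LiCl, THF, 25 °C
Reagents that add atoms: zinc, [Zn]
Why: LiCl-promoted direct insertion of zinc into a benzylic C–Cl bond, a known route to ester-bearing benzylic zinc chlorides; LiCl takes the organozinc off the metal surface and keeps Wurtz coupling low at 25 °C. The reagent is kept as a THF solution, titrated with iodine and used the same day.

Step 4
Reactants: 7 (2S)-5-acetoxy-6,8-bis(2-acetoxy-5-bromobenzyl)-7-methoxyflavanone; 9 2-acetoxybenzylzinc chloride (two molecules are incorporated)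
Product: 10 (2S)-5-acetoxy-6,8-bis[2-acetoxy-5-(2-acetoxybenzyl)benzyl]-7-methoxyflavanone
Conditions: Pd(OAc)2 (5 mol%), SPhos (10 mol%), 9 (3 equiv, slow addition), THF, 25 °C; aq. NH4Cl
Reagents that add atoms: 2-acetoxybenzylzinc chloride (second molecule of 9), CC(=O)Oc1ccccc1C[Zn]Cl
Why: Negishi sp2–sp3 cross-coupling of a functionalised benzylic zinc chloride with an aryl bromide; the closest known reaction type is this same coupling under Pd(OAc)2 and SPhos in THF at room temperature. Pd(OAc)2 is reduced by a little of 9 to zerovalent palladium carrying SPhos, which adds oxidatively to the C5–Br bond of one ring D; the benzyl group passes from zinc to divalent palladium, reductive elimination forms the ring D–CH2 bond and returns zerovalent palladium, and the cycle repeats at the second arm with a second molecule of 9, each turnover releasing one zinc bromide chloride. No ring is closed and no stereocentre is formed. The step needs chemoselectivity for C–Br over the aryl C–OAc bonds, the ester carbonyls and the C4 ketone: palladium with SPhos does not insert into aryl acetates at 25 °C, and benzylic zinc chlorides do not add to esters or ketones without activation. Site selectivity is fixed, because the new bonds can form only where the bromines stand, para to the ring D oxygens; both bromides are flanked only by C–H bonds and are electronically alike, so the second coupling should be as fast as the first. The benzyl group has no β-hydrogen, so reductive elimination has no competitor on palladium, and slow addition of 9 keeps its homocoupling low. The medium contains no base and the reagent is too weakly basic to enolise C3, so ring C should stay closed and the C2 configuration of 7 should pass unchanged into 10.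

Step 5
Reactants: 10 (2S)-5-acetoxy-6,8-bis[2-acetoxy-5-(2-acetoxybenzyl)benzyl]-7-methoxyflavanone
Product: 11 5''-(2''''-hydroxybenzyl)uvarinol, (2S)-5-hydroxy-6,8-bis[2-hydroxy-5-(2-hydroxybenzyl)benzyl]-7-methoxyflavanone
Conditions: HCl (1.25 M in MeOH), THF, 0 °C to rt
Reagents that add atoms: none
Why: Acid-catalysed transesterification of the five aryl acetates with methanol, which carries the acetyl groups off as methyl acetate; phenyl esters exchange readily and the C5 acetate is further activated by the neighbouring carbonyl. Ring C opens through the C3 enolate under base, not in dilute HCl at room temperature, and the C7 methyl ether and the diarylmethane bridges are inert, so 11 should be obtained with the (S) centre intact.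

## Compound list

1 | (S)-pinostrobin, (2S)-5-hydroxy-7-methoxyflavanone | COc1cc(O)c2c(c1)O[C@H](c1ccccc1)CC2=O | starting material
2 | 5-bromo-2-hydroxybenzyl alcohol | OCc1cc(Br)ccc1O | starting material
3 | 4-bromo-6-methylidenecyclohexa-2,4-dien-1-one (ortho-quinone methide, not isolated) | C=C1C=C(Br)C=CC1=O | intermediate
4 | (2S)-6-(5-bromo-2-hydroxybenzyl)-5-hydroxy-7-methoxyflavanone (not isolated) | COc1c(Cc2cc(Br)ccc2O)c(O)c2c(c1)O[C@H](c1ccccc1)CC2=O | intermediate
5 | (2S)-8-(5-bromo-2-hydroxybenzyl)-5-hydroxy-7-methoxyflavanone (not isolated) | COc1cc(O)c2c(c1Cc1cc(Br)ccc1O)O[C@H](c1ccccc1)CC2=O | intermediate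
6 | (2S)-6,8-bis(5-bromo-2-hydroxybenzyl)-5-hydroxy-7-methoxyflavanone | COc1c(Cc2cc(Br)ccc2O)c(O)c2c(c1Cc1cc(Br)ccc1O)O[C@H](c1ccccc1)CC2=O | intermediate
7 | (2S)-5-acetoxy-6,8-bis(2-acetoxy-5-bromobenzyl)-7-methoxyflavanone | COc1c(Cc2cc(Br)ccc2OC(C)=O)c(OC(C)=O)c2c(c1Cc1cc(Br)ccc1OC(C)=O)O[C@H](c1ccccc1)CC2=O | intermediate
8 | 2-(chloromethyl)phenyl acetate | CC(=O)Oc1ccccc1CCl | starting material
9 | 2-acetoxybenzylzinc chloride (LiCl-complexed THF solution) | CC(=O)Oc1ccccc1C[Zn]Cl | intermediate
10 | (2S)-5-acetoxy-6,8-bis[2-acetoxy-5-(2-acetoxybenzyl)benzyl]-7-methoxyflavanone | COc1c(Cc2cc(Cc3ccccc3OC(C)=O)ccc2OC(C)=O)c(OC(C)=O)c2c(c1Cc1cc(Cc3ccccc3OC(C)=O)ccc1OC(C)=O)O[C@H](c1ccccc1)CC2=O | intermediate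
11 | 5''-(2''''-hydroxybenzyl)uvarinol, (2S)-5-hydroxy-6,8-bis[2-hydroxy-5-(2-hydroxybenzyl)benzyl]-7-methoxyflavanone | COc1c(Cc2cc(Cc3ccccc3O)ccc2O)c(O)c2c(c1Cc1cc(Cc3ccccc3O)ccc1O)O[C@H](c1ccccc1)CC2=O | target

## Step count and least certain steps

Total: 5 steps. Longest linear sequence: 4 steps (steps 1, 2, 4 and 5, from 1 through 6, 7 and 10 to 11). The reagent branch (step 3) joins at step 4.

**Step 4, the key step.** The most likely failure is an incomplete twofold coupling. The second C–Br bond may stay unreacted because the benzylic zinc reagent is used up by homocoupling or by slow acetyl transfer within the reagent, leaving mixtures of singly and doubly coupled material. The fallback reverses the polarity and sets out from 7. Cobalt-catalysed zinc insertion (CoBr2, Zn dust, MeCN, rt, with catalytic allyl chloride and CF3CO2H as activators) turns both C–Br bonds into C–Zn bonds. This gives (2S)-5-acetoxy-6,8-bis[2-acetoxy-5-(bromozincio)benzyl]-7-methoxyflavanone F1, which is not isolated. Under the same cobalt catalysis it is coupled with two molecules of chloride 8 as the electrophile, and the sequence comes back to the route at 10. This is known chemistry for aryl bromides bearing esters and ketones, it is base-free, and no ortho-acetoxy benzylic organometallic is needed.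

**Step 1.** Two things can go wrong. The ring A benzylation may stop short of the second arm or run on into ring D when forced, and ring C may open and reclose reversibly on the zinc chelate at 100 °C, eroding the optical purity. The fallback moves the benzylation to an achiral substrate and sets out from 2. Catalogue 2',6'-dihydroxy-4'-methoxyacetophenone F2 is benzylated with two molecules of 2 (ZnCl2, dioxane, 100 °C, forcing conditions now being harmless) to 3',5'-bis(5-bromo-2-hydroxybenzyl)-2',6'-dihydroxy-4'-methoxyacetophenone F3. Claisen–Schmidt condensation with benzaldehyde (KOH, EtOH, rt) gives the (E)-chalcone F4, and oxa-Michael closure (NaOAc, EtOH, reflux) gives the racemic flavanone F5. Preparative chiral HPLC separates F5; the (2R)-enantiomer F6 is set aside, and the (2S)-enantiomer is 6, where the route is rejoined.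

**Step 3.** Wurtz-type dimerisation during insertion, or slow migration of the acetyl group from oxygen to the benzylic carbon on standing, would lower the titre of the reagent. The fallback uses a protecting group that cannot migrate and sets out from 7. Catalogue 2-(benzyloxy)benzyl chloride F7 is converted (Zn dust, LiCl, THF) into 2-(benzyloxy)benzylzinc chloride F8. Coupling of two molecules of F8 with 7 under the conditions of step 4 gives (2S)-5-acetoxy-6,8-bis{2-acetoxy-5-[2-(benzyloxy)benzyl]benzyl}-7-methoxyflavanone F9. Methanolysis with HCl in MeOH removes the three acetates to give (2S)-6,8-bis{5-[2-(benzyloxy)benzyl]-2-hydroxybenzyl}-5-hydroxy-7-methoxyflavanone F10. Hydrogenolysis of the two benzyl ethers (H2, Pd on carbon, EtOAc, rt, stopped at full conversion to spare the C2–O bond) returns to the route at 11.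

**Step 5.** The acetates on ring D are flanked by ortho substituents and may cleave slowly. Longer exposure to acid raises the chance of ring C opening or of ketal formation at C4. The fallback lowers the number of esters to be removed and sets out from 6, omitting step 2. The Negishi coupling is run on the free triphenol, a substrate class that is known to tolerate phenolic OH groups when the zinc reagent is added slowly (9, 4 equiv, Pd(OAc)2, SPhos, THF, 25 °C). This gives (2S)-6,8-bis[5-(2-acetoxybenzyl)-2-hydroxybenzyl]-5-hydroxy-7-methoxyflavanone F11. Its two unhindered outer acetates are then removed under neutral conditions (NH4OAc, MeOH–H2O, rt), arriving at 11.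

## Further compounds

F1 | step 4 | (2S)-5-acetoxy-6,8-bis[2-acetoxy-5-(bromozincio)benzyl]-7-methoxyflavanone | COc1c(Cc2cc([Zn]Br)ccc2OC(C)=O)c(OC(C)=O)c2c(c1Cc1cc([Zn]Br)ccc1OC(C)=O)O[C@H](c1ccccc1)CC2=O
F2 | step 1 | 2',6'-dihydroxy-4'-methoxyacetophenone | CC(=O)c1c(O)cc(OC)cc1O
F3 | step 1 | 3',5'-bis(5-bromo-2-hydroxybenzyl)-2',6'-dihydroxy-4'-methoxyacetophenone | CC(=O)c1c(O)c(Cc2cc(Br)ccc2O)c(OC)c(Cc2cc(Br)ccc2O)c1O
F4 | step 1 | (E)-1-[3,5-bis(5-bromo-2-hydroxybenzyl)-2,6-dihydroxy-4-methoxyphenyl]-3-phenylprop-2-en-1-one | O=C(/C=C/c1ccccc1)c1c(O)c(Cc2cc(Br)ccc2O)c(OC)c(Cc2cc(Br)ccc2O)c1O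
F5 | step 1 | racemic 6,8-bis(5-bromo-2-hydroxybenzyl)-5-hydroxy-7-methoxyflavanone | COc1c(Cc2cc(Br)ccc2O)c(O)c2c(c1Cc1cc(Br)ccc1O)OC(c1ccccc1)CC2=O
F6 | step 1 | (2R)-6,8-bis(5-bromo-2-hydroxybenzyl)-5-hydroxy-7-methoxyflavanone | COc1c(Cc2cc(Br)ccc2O)c(O)c2c(c1Cc1cc(Br)ccc1O)O[C@@H](c1ccccc1)CC2=O
F7 | step 3 | 2-(benzyloxy)benzyl chloride | ClCc1ccccc1OCc1ccccc1
F8 | step 3 | 2-(benzyloxy)benzylzinc chloride | Cl[Zn]Cc1ccccc1OCc1ccccc1
F9 | step 3 | (2S)-5-acetoxy-6,8-bis{2-acetoxy-5-[2-(benzyloxy)benzyl]benzyl}-7-methoxyflavanone | COc1c(Cc2cc(Cc3ccccc3OCc3ccccc3)ccc2OC(C)=O)c(OC(C)=O)c2c(c1Cc1cc(Cc3ccccc3OCc3ccccc3)ccc1OC(C)=O)O[C@H](c1ccccc1)CC2=O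
F10 | step 3 | (2S)-6,8-bis{5-[2-(benzyloxy)benzyl]-2-hydroxybenzyl}-5-hydroxy-7-methoxyflavanone | COc1c(Cc2cc(Cc3ccccc3OCc3ccccc3)ccc2O)c(O)c2c(c1Cc1cc(Cc3ccccc3OCc3ccccc3)ccc1O)O[C@H](c1ccccc1)CC2=O
F11 | step 5 | (2S)-6,8-bis[5-(2-acetoxybenzyl)-2-hydroxybenzyl]-5-hydroxy-7-methoxyflavanone | COc1c(Cc2cc(Cc3ccccc3OC(C)=O)ccc2O)c(O)c2c(c1Cc1cc(Cc3ccccc3OC(C)=O)ccc1O)O[C@H](c1ccccc1)CC2=O
A1 | alternative 1 | 1-[2-hydroxy-4-methoxy-6-(methoxymethoxy)-3,5-bis{2-(methoxymethoxy)-5-[2-(methoxymethoxy)benzyl]benzyl}phenyl]-3-phenylprop-2-yn-1-one | COc1c(Cc2cc(Cc3ccccc3OCOC)ccc2OCOC)c(OCOC)c(C(=O)C#Cc2ccccc2)c(O)c1Cc1cc(Cc2ccccc2OCOC)ccc1OCOC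
A2 | alternative 1 | 5-methoxy-3-(methoxymethoxy)-4,6-bis{2-(methoxymethoxy)-5-[2-(methoxymethoxy)benzyl]benzyl}-2-(trimethylsilyl)phenyl trifluoromethanesulfonate, numbered with the triflate carbon as C1 and the silyl carbon as C2, so that the methoxymethoxy group sits on C3 beside the silyl carbon | COc1c(Cc2cc(Cc3ccccc3OCOC)ccc2OCOC)c(OCOC)c([Si](C)(C)C)c(OS(=O)(=O)C(F)(F)F)c1Cc1cc(Cc2ccccc2OCOC)ccc1OCOC
A3 | alternative 1 | phenylpropiolic acid | OC(=O)C#Cc1ccccc1
A4 | alternative 1 | 7-methoxy-5-(methoxymethoxy)-6,8-bis{2-(methoxymethoxy)-5-[2-(methoxymethoxy)benzyl]benzyl}flavone | COc1c(Cc2cc(Cc3ccccc3OCOC)ccc2OCOC)c(OCOC)c2c(c1Cc1cc(Cc3ccccc3OCOC)ccc1OCOC)oc(-c1ccccc1)cc2=O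
A5 | alternative 2 | (2S)-5-acetoxy-6,8-bis{[2-hydroxy-5-(2-(methoxymethoxy)benzyl)phenyl](methylsulfanyl)methyl}-7-methoxyflavanone, both epimers at each sulfur-bearing carbon | COc1c(C(SC)c2cc(Cc3ccccc3OCOC)ccc2O)c(OC(C)=O)c2c(c1C(SC)c1cc(Cc3ccccc3OCOC)ccc1O)O[C@H](c1ccccc1)CC2=O
A6 | alternative 2 | (2S)-5-acetoxy-7-methoxy-6,8-bis(methylsulfanylmethyl)flavanone | COc1c(CSC)c(OC(C)=O)c2c(c1CSC)O[C@H](c1ccccc1)CC2=O
A7 | alternative 2 | 4-[2-(methoxymethoxy)benzyl]phenol | COCOc1ccccc1Cc1ccc(O)cc1
A8 | alternative 3 | (2S)-5-acetoxy-6,8-bis[2-acetoxy-5-(2-phenyl-4H-1,3,2-benzodioxaborin-4-yl)benzyl]-7-methoxyflavanone, both epimers at each boronate-bearing carbon | COc1c(Cc2cc(C3OB(c4ccccc4)Oc4ccccc34)ccc2OC(C)=O)c(OC(C)=O)c2c(c1Cc1cc(C3OB(c4ccccc4)Oc4ccccc34)ccc1OC(C)=O)O[C@H](c1ccccc1)CC2=O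
A9 | alternative 3 | (2S)-5-acetoxy-6,8-bis(2-acetoxy-5-formylbenzyl)-7-methoxyflavanone | COc1c(Cc2cc(C=O)ccc2OC(C)=O)c(OC(C)=O)c2c(c1Cc1cc(C=O)ccc1OC(C)=O)O[C@H](c1ccccc1)CC2=O
A10 | alternative 3 | phenol | Oc1ccccc1
A11 | alternative 3 | phenylboronic acid | OB(O)c1ccccc1
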